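**Retrosynthetic overview**
- The target is two (2R,3S)-mesquitol units joined from C5 of ring A of one unit (upper) to C6 of ring A of the other (lower). All four stereocentres and all six rings are bought with (−)-mesquitol, so no ring and no stereocentre is made.
- Key disconnection: the C5–C6 biaryl bond, formed by a [3,3]-sigmatropic rearrangement of an aryloxysulfonium in which sulfur on C6 of the upper unit is tethered to O7 of the lower unit.
- Lower unit (phenol partner): 7-OH free, 8-O-benzyl, ring B as diphenylmethylene ketal, reached by tosyl masking of the three exposed phenols.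
- Upper unit (sulfoxide partner): tetra-O-benzylmesquitol carrying a methylsulfinyl group at C6.
- End game: Raney Ni removes the tether sulfur, then one hydrogenolysis removes every protecting group.

Assumption: (−)-mesquitol, (2R,3S), is bought as the catalogued natural product (also isolable in bulk from Prosopis juliflora heartwood); the biaryl axis has no stereodescriptor in the target and is not controlled.

**Step 1**
Reactants: 1 (−)-mesquitol
Product: 3 (2R,3S)-8-O-benzyl-7,3',4'-tri-O-tosylmesquitol, via tritosylate 2 (not isolated)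
Conditions: TsCl (3.05 equiv), K2CO3, acetone, 0 °C → rt; then BnBr (1.5 equiv), KI (cat.), 56 °C, one pot, Ar
Reagents that add atoms: p-toluenesulfonyl chloride Cc1ccc(S(Cl)(=O)=O)cc1; benzyl bromide BrCc1ccccc1
Why: Kinetic O-sulfonylation takes the three exposed phenols (3'-OH, 4'-OH and the outer 7-OH) and leaves the 8-OH, wedged between O1 and O7, for the following Williamson benzylation (the monotosylate route to catechol monoethers); no stereocentre is involved.

**Step 2**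
Reactants: 3 (2R,3S)-8-O-benzyl-7,3',4'-tri-O-tosylmesquitol
Product: 4 (2R,3S)-8-O-benzylmesquitol
Conditions: Mg turnings (12 equiv), MeOH/THF, rt, sonication, Ar; aq NH4Cl
Reagents that add atoms: none
Why: Reductive S–O cleavage (Mg/MeOH detosylation) frees the three phenols at room temperature, avoiding hot alkali that could epimerise C2, and leaves the benzyl ether intact.

**Step 3**
Reactants: 4 (2R,3S)-8-O-benzylmesquitol
Product: 5 (2R,3S)-8-(benzyloxy)-2-(2,2-diphenyl-1,3-benzodioxol-5-yl)chromane-3,7-diol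
Conditions: Ph2CCl2 (1.1 equiv), K2CO3, MeCN, rt, Ar
Reagents that add atoms: dichlorodiphenylmethane ClC(Cl)(c1ccccc1)c1ccccc1
Why: Ketalisation with a gem-dichloride needs two adjacent phenols, so only the ring B catechol closes to the diphenylmethylene ketal and the lone 7-OH stays free.

**Step 4**
Reactants: 1 (−)-mesquitol
Product: 6 (2R,3S)-7,8,3',4'-tetra-O-benzylmesquitol
Conditions: BnBr (4.4 equiv), K2CO3, DMF, rt, Ar
Reagents that add atoms: benzyl bromide BrCc1ccccc1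
Why: Williamson etherification under carbonate base alkylates the four phenols only, as in the standard tetra-O-benzylation of catechin; the secondary 3-OH and both stereocentres are untouched.

**Step 5**
Reactants: 6 (2R,3S)-7,8,3',4'-tetra-O-benzylmesquitol
Product: 7 (2R,3S)-7,8,3',4'-tetra-O-benzyl-6-(methylsulfanyl)mesquitol
Conditions: [Me2S–SMe]BF4 (DMTSF, 1.2 equiv), NaHCO3, CH2Cl2/MeCN, 0 °C → rt
Reagents that add atoms: dimethyl(methylthio)sulfonium tetrafluoroborate C[S+](C)SC.F[B-](F)(F)F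
Why: Electrophilic aromatic sulfenylation goes to C6, the only carbon that is para to O1 and ortho to the coplanar 7-benzyloxy group (C5 is para only to the twisted 8-O and peri to C4; ring B has a single para donor).

**Step 6**
Reactants: 7 (2R,3S)-7,8,3',4'-tetra-O-benzyl-6-(methylsulfanyl)mesquitol
Product: 8 (2R,3S)-7,8,3',4'-tetra-O-benzyl-6-(methylsulfinyl)mesquitol
Conditions: mCPBA (1.0 equiv), CH2Cl2, −78 → −40 °C
Reagents that add atoms: mCPBA OOC(=O)c1cccc(Cl)c1
Why: Chemoselective sulfide-to-sulfoxide oxidation; the new sulfur stereocentre forms as a roughly 1:1 mixture, which does not matter because sulfur is removed in step 8.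

**Step 7**
Reactants: 5 (2R,3S)-8-(benzyloxy)-2-(2,2-diphenyl-1,3-benzodioxol-5-yl)chromane-3,7-diol; 8 (2R,3S)-7,8,3',4'-tetra-O-benzyl-6-(methylsulfinyl)mesquitol
Product: 11 protected 5→6 biaryl (upper unit: 7,8,3',4'-tetra-O-benzyl-6-(methylsulfanyl)mesquitol-5-yl; lower unit: 8-O-benzyl-3',4'-O-(diphenylmethylene)mesquitol bonded at C6, 7-OH free), via aryloxysulfonium salt 9 (not isolated), via bis-trifluoroacetate 10 (not isolated)
Conditions: 5 (1.0 equiv), 8 (1.2 equiv), (CF3CO)2O (4.5 equiv), CH2Cl2, −40 → 0 °C; evaporate; K2CO3 (cat.), MeOH, 0 °C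
Reagents that add atoms: none
Why: The anhydride-activated sulfoxide is captured by the 7-OH (both 3-OH groups are transiently trifluoroacetylated) and the resulting S–O sulfonium undergoes a charge-accelerated [3,3]-sigmatropic rearrangement (interrupted Pummerer, sulfonium-Claisen type) that joins the only free ortho carbon of the phenol (C6) to the only free ortho carbon of the sulfonium ring (C5), after which tautomerisation rearomatises both rings and methanolysis removes the trifluoroacetates; no stereocentre is touched.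

**Step 8**
Reactants: 11 protected 5→6 biaryl with 6-SMe on the upper unit
Product: 12 protected 5→6 biaryl without sulfur (upper unit: 7,8,3',4'-tetra-O-benzylmesquitol-5-yl; lower unit as in 11)
Conditions: Raney Ni (W-2, excess), EtOH/THF, rt
Reagents that add atoms: none
Why: Raney Ni desulfurisation (reductive C–S hydrogenolysis) replaces the tether sulfur at C6 of the upper unit by hydrogen.

**Step 9**
Reactants: 12 protected 5→6 biaryl without sulfur
Product: 13 (−)-mesquitol-(5→6)-(−)-mesquitol (CNP0319747.1)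
Conditions: H2 (1 atm), Pd(OH)2/C, THF/MeOH (1:1), rt; filtration and concentration under Ar
Reagents that add atoms: none
Why: Catalytic hydrogenolysis cleaves the five benzyl ethers and the diphenylmethylene ketal under conditions that leave the benzylic C2–O1 bonds and the four (2R,3S) stereocentres of flavan-3-ols intact.

**Compound list**
1 | (−)-mesquitol, (2R,3S)-2-(3,4-dihydroxyphenyl)chromane-3,7,8-triol | O[C@H]1Cc2ccc(O)c(O)c2O[C@@H]1c1ccc(O)c(O)c1 | starting material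
2 | (2R,3S)-7,3',4'-tri-O-tosylmesquitol (8-OH and 3-OH free) | O[C@H]1Cc2ccc(OS(=O)(=O)c3ccc(C)cc3)c(O)c2O[C@@H]1c1ccc(OS(=O)(=O)c2ccc(C)cc2)c(OS(=O)(=O)c2ccc(C)cc2)c1 | intermediate
3 | (2R,3S)-8-O-benzyl-7,3',4'-tri-O-tosylmesquitol | O[C@H]1Cc2ccc(OS(=O)(=O)c3ccc(C)cc3)c(OCc3ccccc3)c2O[C@@H]1c1ccc(OS(=O)(=O)c2ccc(C)cc2)c(OS(=O)(=O)c2ccc(C)cc2)c1 | intermediate
4 | (2R,3S)-8-(benzyloxy)-2-(3,4-dihydroxyphenyl)chromane-3,7-diol | O[C@H]1Cc2ccc(O)c(OCc3ccccc3)c2O[C@@H]1c1ccc(O)c(O)c1 | intermediate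
5 | (2R,3S)-8-(benzyloxy)-2-(2,2-diphenyl-1,3-benzodioxol-5-yl)chromane-3,7-diol | O[C@H]1Cc2ccc(O)c(OCc3ccccc3)c2O[C@@H]1c1ccc2OC(c3ccccc3)(c3ccccc3)Oc2c1 | intermediate
6 | (2R,3S)-7,8-bis(benzyloxy)-2-[3,4-bis(benzyloxy)phenyl]chroman-3-ol | O[C@H]1Cc2ccc(OCc3ccccc3)c(OCc3ccccc3)c2O[C@@H]1c1ccc(OCc2ccccc2)c(OCc2ccccc2)c1 | intermediate
7 | (2R,3S)-7,8-bis(benzyloxy)-2-[3,4-bis(benzyloxy)phenyl]-6-(methylsulfanyl)chroman-3-ol | O[C@H]1Cc2cc(SC)c(OCc3ccccc3)c(OCc3ccccc3)c2O[C@@H]1c1ccc(OCc2ccccc2)c(OCc2ccccc2)c1 | intermediate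
8 | (2R,3S)-7,8-bis(benzyloxy)-2-[3,4-bis(benzyloxy)phenyl]-6-(methylsulfinyl)chroman-3-ol, both sulfur epimers | O[C@H]1Cc2cc(S(C)=O)c(OCc3ccccc3)c(OCc3ccccc3)c2O[C@@H]1c1ccc(OCc2ccccc2)c(OCc2ccccc2)c1 | intermediate
9 | S-methyl aryloxysulfonium trifluoroacetate: sulfur on C6 of the 3-O-trifluoroacetate of 6, bonded to O7 of the 3-O-trifluoroacetate of 5 | FC(F)(F)C(=O)O[C@H]1Cc2cc([S+](C)Oc3ccc4C[C@H](OC(=O)C(F)(F)F)[C@@H](c5ccc6OC(c7ccccc7)(c7ccccc7)Oc6c5)Oc4c3OCc3ccccc3)c(OCc3ccccc3)c(OCc3ccccc3)c2O[C@@H]1c1ccc(OCc2ccccc2)c(OCc2ccccc2)c1.[O-]C(=O)C(F)(F)F | intermediate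
10 | bis(3-O-trifluoroacetate) of 11 | FC(F)(F)C(=O)O[C@H]1Cc2c(-c3cc4C[C@H](OC(=O)C(F)(F)F)[C@@H](c5ccc6OC(c7ccccc7)(c7ccccc7)Oc6c5)Oc4c(OCc4ccccc4)c3O)c(SC)c(OCc3ccccc3)c(OCc3ccccc3)c2O[C@@H]1c1ccc(OCc2ccccc2)c(OCc2ccccc2)c1 | intermediate
11 | 5→6 biaryl: (2R,3S)-7,8,3',4'-tetra-O-benzyl-6-(methylsulfanyl)mesquitol bonded through C5 to C6 of (2R,3S)-8-O-benzyl-3',4'-O-(diphenylmethylene)mesquitol (7-OH free) | O[C@H]1Cc2c(-c3cc4C[C@H](O)[C@@H](c5ccc6OC(c7ccccc7)(c7ccccc7)Oc6c5)Oc4c(OCc4ccccc4)c3O)c(SC)c(OCc3ccccc3)c(OCc3ccccc3)c2O[C@@H]1c1ccc(OCc2ccccc2)c(OCc2ccccc2)c1 | intermediate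
12 | 5→6 biaryl: (2R,3S)-7,8,3',4'-tetra-O-benzylmesquitol bonded through C5 to C6 of (2R,3S)-8-O-benzyl-3',4'-O-(diphenylmethylene)mesquitol (7-OH free) | O[C@H]1Cc2c(-c3cc4C[C@H](O)[C@@H](c5ccc6OC(c7ccccc7)(c7ccccc7)Oc6c5)Oc4c(OCc4ccccc4)c3O)cc(OCc3ccccc3)c(OCc3ccccc3)c2O[C@@H]1c1ccc(OCc2ccccc2)c(OCc2ccccc2)c1 | intermediate
13 | (−)-mesquitol-(5→6)-(−)-mesquitol, all four centres (2R,3S) | Oc1ccc([C@H]2Oc3c(cc(-c4cc(O)c(O)c5c4C[C@H](O)[C@@H](c4ccc(O)c(O)c4)O5)c(O)c3O)C[C@@H]2O)cc1O | target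

**Totals**
Total steps: 9. Longest linear sequence: 6 (steps 1, 2, 3, 7, 8, 9; the branch of steps 4, 5, 6 joins at step 7).

**Steps most likely to fail and their fallbacks**

Step 7 (biaryl coupling). The S-methyl group can undergo a classical Pummerer reaction, the ketal of 5 sees trifluoroacetic acid, and the new bond forms at the hindered C5 next to C4. The fallback gives up the sulfur tether and joins the rings by oxidative phenol–arene cross-coupling. It sets out from 6: MgBr2·OEt2 in toluene/Et2O removes the benzyl group on the oxygen flanked by O1 and O7 by chelation, giving (2R,3S)-7,3',4'-tri-O-benzylmesquitol F6 with the 8-OH free. F6 is oxidised with PhI(OCOCF3)2 in (CF3)2CHOH/CH2Cl2 at −40 °C in the presence of 6 (2 equiv). The phenoxenium-type intermediate is attacked at C5, para to the 8-OH, by the nucleophilic C6 of 6, giving the hepta-O-benzyl 5→6 biaryl F7. Hydrogenolysis of F7 under the conditions of step 9 comes back to the route at 13.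

Step 1 (one-pot differentiation of four phenols). Over- or under-tosylation and incomplete discrimination of the 8-OH would give mixtures. The fallback protects the catechols pairwise first and then unmasks ring A. It sets out from 1: Ph2CCl2 (2.3 equiv), K2CO3, MeCN gives 7,8:3',4'-bis-O-(diphenylmethylene)mesquitol F1. BCl3 (2.2 equiv), CH2Cl2, −78 °C, then aq NaHCO3 should cleave the ring A ketal first, because only there can the Lewis acid sit between O1 and O8, giving 3',4'-O-(diphenylmethylene)mesquitol F2. With a single catechol left, TsCl (1.0 equiv), Et3N, CH2Cl2, −20 °C gives 3',4'-O-(diphenylmethylene)-7-O-tosylmesquitol F3. BnBr, K2CO3, acetone gives 8-O-benzyl-3',4'-O-(diphenylmethylene)-7-O-tosylmesquitol F4, and Mg/MeOH comes back to the route at 5.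

Step 5 (direct C–H sulfenylation). The reagent may be too weak an electrophile for the benzyl-protected ring, or ring B may compete. The fallback replaces it by halogenation and halogen–metal exchange. It sets out from 6: NBS, CH2Cl2, −40 °C gives 6-bromo-7,8,3',4'-tetra-O-benzylmesquitol F5. n-BuLi (2.2 equiv, the first equivalent deprotonates the 3-OH), THF, −78 °C, then MeSSMe comes back to the route at 7.

**Further compounds**
F1 | step 1 | (2R,3S)-7,8:3',4'-bis-O-(diphenylmethylene)mesquitol | O[C@H]1Cc2ccc3OC(c4ccccc4)(c4ccccc4)Oc3c2O[C@@H]1c1ccc2OC(c3ccccc3)(c3ccccc3)Oc2c1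
F2 | step 1 | (2R,3S)-3',4'-O-(diphenylmethylene)mesquitol | O[C@H]1Cc2ccc(O)c(O)c2O[C@@H]1c1ccc2OC(c3ccccc3)(c3ccccc3)Oc2c1
F3 | step 1 | (2R,3S)-3',4'-O-(diphenylmethylene)-7-O-tosylmesquitol | O[C@H]1Cc2ccc(OS(=O)(=O)c3ccc(C)cc3)c(O)c2O[C@@H]1c1ccc2OC(c3ccccc3)(c3ccccc3)Oc2c1
F4 | step 1 | (2R,3S)-8-O-benzyl-3',4'-O-(diphenylmethylene)-7-O-tosylmesquitol | O[C@H]1Cc2ccc(OS(=O)(=O)c3ccc(C)cc3)c(OCc3ccccc3)c2O[C@@H]1c1ccc2OC(c3ccccc3)(c3ccccc3)Oc2c1
F5 | step 5 | (2R,3S)-6-bromo-7,8,3',4'-tetra-O-benzylmesquitol | O[C@H]1Cc2cc(Br)c(OCc3ccccc3)c(OCc3ccccc3)c2O[C@@H]1c1ccc(OCc2ccccc2)c(OCc2ccccc2)c1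
F6 | step 7 | (2R,3S)-7,3',4'-tri-O-benzylmesquitol (8-OH free) | O[C@H]1Cc2ccc(OCc3ccccc3)c(O)c2O[C@@H]1c1ccc(OCc2ccccc2)c(OCc2ccccc2)c1
F7 | step 7 | 5→6 biaryl of (2R,3S)-7,3',4'-tri-O-benzylmesquitol (through C5, 8-OH free) and (2R,3S)-7,8,3',4'-tetra-O-benzylmesquitol (through C6) | O[C@H]1Cc2c(-c3cc4C[C@H](O)[C@@H](c5ccc(OCc6ccccc6)c(OCc6ccccc6)c5)Oc4c(OCc4ccccc4)c3OCc3ccccc3)cc(OCc3ccccc3)c(O)c2O[C@@H]1c1ccc(OCc2ccccc2)c(OCc2ccccc2)c1
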